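If the next flask is to stay at 5 °C and carry less homo dimer than the south-west run, the choice lies in how substrate and reagent meet, and one number read from the runs at that temperature can judge those recipes; what temperature does to homo dimer the runs do not show.

| flask | substrate | reagent | temperature | remark | time |
|---|---|---|---|---|---|
| south-west | 0.20 M | 0.19 M | 5 °C | run made earlier |  |
| west | 0.20 M | 0.38 M | 5 °C | run made earlier |  |
| dusk | 0.20 M | 0.190 M | 5 °C | everything together at the start | 8.0 min |
| spring | 0.20 M (fed, over 6.0 min) | 0.190 M | 5 °C | all else is in the flask from the start; the feed brings no volume worth counting | 8.0 min |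
| summer | 0.20 M (in portions, 2, over 6.0 min) | 0.190 M | 5 °C | first portion at the start, last at 6.0 min | 8.0 min |
| winter | 0.20 M | 0.190 M (fed, over 6.0 min) |  | the addition at −15 °C, then warmed to 5 °C; the feed brings no volume worth counting | 8.0 min |
| dawn | 0.20 M | 0.190 M |  | everything together at the start at −15 °C, warmed to 5 °C at 6.0 min | 8.0 min |

| run | time / min | homo dimer / % | target / % |
|---|---|---|---|
| south-west | 0.417 | 13.4 | 25.9 |
| south-west | 1.33 | 21.3 | 52.4 |
| south-west | 2.00 | 21.8 | 60.0 |
| south-west | 3.00 | 23.7 | 65.0 |
| south-west | 5.00 | 24.0 | 71.2 |
| west | 0.200 | 7.0 | 20.9 |
| west | 0.667 | 11.3 | 61.3 |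
| west | 1.00 | 11.6 | 72.8 |
| west | 1.50 | 12.2 | 81.5 |
| west | 2.50 | 12.5 | 86.6 |

(readings scatter by 0.5 percentage points)

- a species is counted by the substrate in it: one homo dimer counts as two
- reactions considered so far: substrate + reagent -> intermediate + released group; intermediate -> target; 2 substrate -> homo dimer; substrate -> decomposition product
- the earlier runs do not show what temperature does; that part of a forecast is a guess

* which flask leads in amount of homo dimer, in percent of the substrate charged ("all alike" within 1.5 percentage points) (dusk / spring / summer / winter / dawn / all alike)
* how much homo dimer is there at the end, in percent of the substrate charged: dusk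
* how much homo dimer is there at the end, in percent of the substrate charged: spring
* how much homo dimer is there at the end, in percent of the substrate charged: summer
* how much homo dimer is there at the end, in percent of the substrate charged: winter
* how much homo dimer is there at the end, in percent of the substrate charged: dawn

Let A and B be substrate and reagent, both as fractions of the substrate charge. At any moment, substrate goes to homo dimer and through reagent in the proportion s·A/B, where s is the dimer ratio, a selectivity factor for 5 °C. Both paths are second order, so the final dimer share follows the opening B/A, and halving both concentrations doubles the clock.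

In the west run, the last reading of dimer is 12.5 %. Taking A as 0.5 on average, and B as its opening value less 0.5 of the reagent spent:

s = 0.143 × 1.46 / 0.5 = 0.418

Integrated to the end of the substrate, the rule returns 23.6 % for the south-west run, against 24.0 % read there.

Summer's first portion opens at the west run's B/A, and its 6.0 min equal 3.00 min on the west clock, later than the last west reading:

first portion: 6.25 % of the charge

The second portion meets reagent at B/A = 1.02. Run out, it gives:

second portion, run out: 10.9 %

Its remaining time equals 1.00 min on the south-west clock, where the readings interpolate to 76.9 % of the last reading: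

summer at the end: 14.6 %

Spring opens with no substrate in the flask and winter with no reagent, so the next charge is substrate in portions or by feed, not reagent fed onto substrate, although s is read at 5 °C and winter's addition runs at −15 °C.

The forecast has winter leading, with dusk 24.5 %, spring 14 %, summer 16 %, above this reckoning, winter 40 % and dawn 24 %, saying of winter: “Substrate then sits with little reagent, so dimer is worst”.

The flasks give dusk 24.3 %, spring 12.4 %, summer 15.3 %, winter 31.5 % and dawn 19.1 %, so winter leads. Summer holds 5.92 % at 6.00 min, against the reckoned 6.25 %, and 15.3 % at the end, against 14.6 %.

    substrate + reagent → intermediate + released group (k = 0.109 L mol⁻¹ s⁻¹, Ea = 44.0 kJ mol⁻¹)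
    intermediate → target (k = 0.153 s⁻¹, Ea = 70.0 kJ mol⁻¹)
    2 substrate → homo dimer (k = 0.0240 L mol⁻¹ s⁻¹, Ea = 56.0 kJ mol⁻¹)
    substrate → decomposition product (k = 2.31 × 10⁻⁵ s⁻¹, Ea = 86.0 kJ mol⁻¹)
    (constants at 5 °C)

The neighbour of spring is charged with 0.34 M of substrate. At 8.00 min it holds 16.5 % of substrate and 3.94 % of its reagent charge, so s·A/B stands at 3.13, above spring's 0.250. That neighbour ends with 53.6 % of target and 29.6 % of homo dimer.

(The data were generated by integration on assumed constants, noise included.)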